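**Retrosynthetic overview**

- Target: 2,9-dichloro-5,6-dimethoxy-11,12-dihydroindolo[2,3-a]carbazole. The last disconnection puts blocking bromines back on C1 and C10; they are removed at the end by chemoselective hydrogenolysis.
- Key disconnection: both pyrrole rings at once, through C6a–C6b, C4a–C4b, N11–C11a and N12–C11b, back to 4,5-dimethoxycatechol and two molecules of (2-bromo-3-chlorophenyl)hydrazine (twofold Bucherer–Fischer annulation).
- Feature on which the strategy rests: the central benzene ring (C4b, C5, C6, C6a, C11a, C11b) is a masked 4,5-dimethoxycatechol. C11a and C11b (the pyrrole C2 atoms, bearing N11 and N12) are its former C–OH carbons, C6a and C4b (the pyrrole C3 atoms) its former C–H carbons, and C5 and C6 keep the methoxy groups.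
- Precursors: the catechol from 3,4-dimethoxyphenol via the ortho-quinone; the hydrazine from 2-bromo-3-chloroaniline by diazotization and reduction.
- Ring order: the central ring and the two chlorobenzo rings are bought; the two pyrrole rings close one after the other in the same flask, through a monoannulated carbazol-1-ol.

Key step: step 4

Remark on the chemistry: in step 4 bisulfite is assumed to act as in the Bucherer reaction of naphthols, by conjugate addition to the ring-protonated dienone tautomer, while the hydrazine condenses at the carbonyl carbon. Compound 3 is made fresh and kept under argon.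

**Step 1**
Reactants: 1 3,4-dimethoxyphenol
Product: 2 4,5-dimethoxy-1,2-benzoquinone (4,5-dimethoxycyclohexa-3,5-diene-1,2-dione)
Conditions: IBX (1.1 equiv), DMF, rt, dark
Reagents that add atoms: 2-iodoxybenzoic acid (IBX), O=C1OI(=O)(O)c2ccccc12
Why: IBX ortho-oxygenation of an electron-rich phenol (aryloxy-iodane, oxygen transfer to the ortho carbon, then oxidation of the iodine-bound catechol) should occur at C6, the unhindered ortho position para to the 3-methoxy group, and 2 is a stable quinone that can be crystallized.

**Step 2**
Reactants: 2 4,5-dimethoxy-1,2-benzoquinone
Product: 3 4,5-dimethoxybenzene-1,2-diol (4,5-dimethoxycatechol)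
Conditions: Na2S2O4, EtOAc–H2O, rt, argon
Reagents that add atoms: none
Why: Dithionite reduction of an ortho-quinone to the catechol is fast in a two-phase system and leaves the methoxy groups untouched; 3 is used at once because it reoxidizes in air.

**Step 3**
Reactants: 4 2-bromo-3-chloroaniline
Product: 6 (2-bromo-3-chlorophenyl)hydrazine, via 2-bromo-3-chlorobenzenediazonium chloride 5 (not isolated)
Conditions: NaNO2, conc. HCl, H2O, 0 °C; then SnCl2·2H2O, conc. HCl, 0 °C to rt; NaOH (aq) work-up
Reagents that add atoms: sodium nitrite, [Na+].[O-]N=O (the second nitrogen of 6); hydrogen chloride, Cl (chloride counter-ion of 5 only)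
Why: Diazotization followed by SnCl2 reduction of the diazonium salt is the standard arylhydrazine synthesis and leaves the aryl C–Br and C–Cl bonds intact.

**Step 4**
Reactants: 3 4,5-dimethoxybenzene-1,2-diol; 6 (2-bromo-3-chlorophenyl)hydrazine (2.5 equiv)
Product: 8 1,10-dibromo-2,9-dichloro-5,6-dimethoxy-11,12-dihydroindolo[2,3-a]carbazole, via 8-bromo-7-chloro-3,4-dimethoxy-9H-carbazol-1-ol 7 (not isolated)
Conditions: NaHSO3 (40% aq, excess), dioxane–H2O, argon, sealed tube, 130 °C; then HCl (aq)–AcOH, 100 °C
Reagents that add atoms: none
Why: Proposed new method: each C–OH carbon of 3 is meta to one methoxy carbon (resorcinol-type) and para to the other, so ring protonation at C6 (later C3, catechol numbering) should give a methoxy-conjugated dienone that bisulfite holds as its conjugate adduct; 6 condenses at the carbonyl carbon and loss of bisulfite leaves the aryl hydrazone, the tautomer of an N,N'-diarylhydrazine. Acid then drives a [3,3] shift of the ene-hydrazine form that joins the one free ortho carbon of the bromo-chloro ring to C6 of the central ring, the aniline nitrogen adds to the C1 iminium carbon (5-exo-trig) and ammonia leaves with rearomatization to give carbazol-1-ol 7. Compound 7 is a naphthol-like phenol whose keto form (a 2H-carbazol-1-one, the oxidation-level analogue of the 1-oxotetrahydrocarbazoles of classical Fischer routes to this ring system) keeps the indole aromatic, and it repeats the sequence at its C1–OH and C2–H (carbazole numbering) to close the second pyrrole ring, again 5-exo-trig. The closest known reaction is the Bucherer carbazole synthesis of naphthols with arylhydrazines and NaHSO3, combined with Fischer indolization; it has not been shown on a benzene-ring catechol or twice on one ring. No stereocentre arises; the step needs regiocontrol on three rings, secured by the bromine ortho to nitrogen in 6 (C–C bond formation only para to chlorine), by the single free CH next to each oxygenated carbon of 3, and by the methoxy groups para to each hydrazo nitrogen, which close the para-benzidine and para-semidine channels on the central ring.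

**Step 5**
Reactants: 8 1,10-dibromo-2,9-dichloro-5,6-dimethoxy-11,12-dihydroindolo[2,3-a]carbazole
Product: 9 borregomycin E (2,9-dichloro-5,6-dimethoxy-11,12-dihydroindolo[2,3-a]carbazole)
Conditions: H2 (1 atm), 10% Pd/C, NaOAc, THF–MeOH, rt, stopped after uptake of 2 equiv H2
Reagents that add atoms: none
Why: Palladium-catalysed hydrogenolysis cleaves aryl C–Br bonds much faster than aryl C–Cl bonds (chemoselective hydrodehalogenation), so with NaOAc as HBr scavenger and controlled hydrogen uptake only the two blocking bromines should be removed.

**Compound list**

1 | 3,4-dimethoxyphenol | COc1ccc(O)cc1OC | starting material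
2 | 4,5-dimethoxy-1,2-benzoquinone | COC1=CC(=O)C(=O)C=C1OC | intermediate
3 | 4,5-dimethoxybenzene-1,2-diol | COc1cc(O)c(O)cc1OC | intermediate
4 | 2-bromo-3-chloroaniline | Nc1cccc(Cl)c1Br | starting material
5 | 2-bromo-3-chlorobenzenediazonium chloride | N#[N+]c1cccc(Cl)c1Br.[Cl-] | intermediate
6 | (2-bromo-3-chlorophenyl)hydrazine | NNc1cccc(Cl)c1Br | intermediate
7 | 8-bromo-7-chloro-3,4-dimethoxy-9H-carbazol-1-ol | COc1cc(O)c2[nH]c3c(Br)c(Cl)ccc3c2c1OC | intermediate
8 | 1,10-dibromo-2,9-dichloro-5,6-dimethoxy-11,12-dihydroindolo[2,3-a]carbazole | COc1c(OC)c2c3ccc(Cl)c(Br)c3[nH]c2c2[nH]c3c(Br)c(Cl)ccc3c12 | intermediate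
9 | borregomycin E (2,9-dichloro-5,6-dimethoxy-11,12-dihydroindolo[2,3-a]carbazole) | COc1c(OC)c2c3ccc(Cl)cc3[nH]c2c2[nH]c3cc(Cl)ccc3c12 | target

**Step count**

Total steps: 5. Longest linear sequence: 4 steps (steps 1, 2, 4, 5); the hydrazine branch is steps 3, 4, 5.

**Steps most likely to fail**

1. Step 4 (proposed new method). The benzene-ring catechol may not ketonize far enough for the exchange of C–O for C–N, so that no hydrazo compound forms. The diarylhydrazine may also go over to N–N cleavage, disproportionation or semidine-type migration faster than the [3,3] shift, and a methoxy group may be lost through the enol-ether form of the keto tautomer. The fallback uses known reaction types, sets out from 3 and comes back at 9, so that step 5 falls away. Compound 3 is treated with Tf2O and pyridine in CH2Cl2 at 0 °C to give 4,5-dimethoxy-1,2-phenylene bis(trifluoromethanesulfonate) F1. Twofold Buchwald–Hartwig amination with 3-chloroaniline (Pd(OAc)2, rac-BINAP, Cs2CO3, toluene, 100 °C; the triflates react, the aryl chloride should not with this ligand) gives N1,N2-bis(3-chlorophenyl)-4,5-dimethoxybenzene-1,2-diamine F2. Twofold oxidative cyclization of the two diarylamine units (catalytic Pd(OAc)2, pivalic acid, K2CO3, air, 110 °C; C–H/C–H coupling of diarylamines to carbazoles) then closes both pyrrole rings. Coupling on the central ring can occur only at the free CH next to each nitrogen; on the chloroaryl ring it is expected mainly at the less hindered carbon para to chlorine. This gives 9 directly.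

2. Step 5. Hydrogenolysis may run on into the C–Cl bonds once the C–Br bonds are gone, or stall after the first debromination if sparingly soluble material coats the catalyst. The fallback sets out from 8 and comes back at 9. It is a radical chain reduction with Bu3SnH and AIBN in dioxane at 100 °C, in which the stannyl radical abstracts bromine from the arene but not chlorine. No new compound arises (F0).

3. Step 1. Oxygen transfer may go in part to the hindered ortho position C2, or the quinone may be degraded further in the oxidizing medium. The fallback sets out from 1 and comes back at 3, bypassing 2 and step 2. Magnesium-mediated ortho-formylation of 1 (MgCl2, Et3N, paraformaldehyde, MeCN, reflux) at the free, unhindered ortho position gives 2-hydroxy-4,5-dimethoxybenzaldehyde F3. Dakin oxidation (H2O2, NaOH aq, argon, 0 °C to rt, then acidification) converts the formyl group into the second hydroxyl and gives 3.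

**Further compounds**

F1 | step 4 | 4,5-dimethoxy-1,2-phenylene bis(trifluoromethanesulfonate) | COc1cc(OS(=O)(=O)C(F)(F)F)c(OS(=O)(=O)C(F)(F)F)cc1OC
F2 | step 4 | N1,N2-bis(3-chlorophenyl)-4,5-dimethoxybenzene-1,2-diamine | COc1cc(Nc2cccc(Cl)c2)c(Nc2cccc(Cl)c2)cc1OC
F0 | step 5 | none | none
F3 | step 1 | 2-hydroxy-4,5-dimethoxybenzaldehyde | COc1cc(O)c(C=O)cc1OC
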